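**Target:** CNP0212540.3, (2E)-1-[(1S,2S)-2-[(4Z)-6-(2,5-dihydroxy-3-methylphenyl)-4-methyl-2-oxohex-4-en-1-yl]-1,2-dimethylcyclopentyl]-4-hydroxy-4-methyl-pent-2-en-1-one. Both ring carbons are S, the ring methyls are cis, the trisubstituted alkene is Z and the enone is E.

## Retrosynthetic overview

1. End game: global desilylation ⇐ dithiane hydrolysis ⇐ enone from an (E)-alkenyllithium added to a neopentyl aldehyde, then oxidation.
2. C-2 ketone and Z-alkene of the long arm: alkylation of a 2-lithio-1,3-dithiane (acyl anion of the ring CH2CHO arm) with a (Z)-allylic bromide made by Still–Gennari olefination of an arylacetaldehyde (arene from 2-allyl-6-methylphenol).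
3. Core: cis-fused δ-lactone ⇐ ozonolysis of a regiodefined silyl enol ether ⇐ Me2CuLi/TMSCl addition to a bicyclo[3.3.0]octenone ⇐ Wacker oxidation/aldol condensation of (S)-2-allyl-2-methylcyclopentanone.
4. Chirality: ketoreductase desymmetrisation of achiral 2-allyl-2-methylcyclopentane-1,3-dione; the leftover ketone is then removed and the carbinol oxidised.
5. Ring order: ring A (the cyclopentane) is present from the start; ring B (a temporary fused cyclopentenone) is closed second by aldol condensation and opened again by ozonolysis; the arene is bought.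

Assumption: a Prelog-selective ketoreductase with NADP+/isopropanol recycling and the bis(trifluoroethyl) phosphonopropanoate are taken as off-the-shelf items.

## Route

**Core (ring A, both quaternary carbons)**

Step 1
Reactants: 1 2-methylcyclopentane-1,3-dione; 2 3-bromoprop-1-ene (allyl bromide)
Product: 3 2-methyl-2-(prop-2-en-1-yl)cyclopentane-1,3-dione
Conditions: NaOH (1 M aq.), rt, 48 h
Reagents that add atoms: none
Why: C-alkylation of the stabilised 1,3-dione enolate by a reactive allylic halide gives the achiral, prochiral 2,2-disubstituted dione, which has no stereocentre yet.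

Step 2
Reactants: 3 2-methyl-2-(prop-2-en-1-yl)cyclopentane-1,3-dione
Product: 4 (2S,3S)-3-hydroxy-2-methyl-2-(prop-2-en-1-yl)cyclopentan-1-one
Conditions: ketoreductase (NADPH-dependent alcohol dehydrogenase class, Prelog-selective), NADP+ (cat.), i-PrOH (10 vol%), KH2PO4/K2HPO4 buffer pH 7.0, 30 °C
Reagents that add atoms: none
Why: In this enzymatic desymmetrising carbonyl reduction the active site tells the methyl from the allyl group, so hydride from NADPH reaches only one of the two enantiotopic C=O groups and only one of its faces, which fixes the quaternary carbon (S) and the carbinol (S) in a single catalytic event, the known yeast-reductase outcome for 2,2-disubstituted cyclopentane-1,3-diones.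

Step 3
Reactants: 4 (2S,3S)-3-hydroxy-2-methyl-2-(prop-2-en-1-yl)cyclopentan-1-one
Product: 5 N'-[(1E,2R,3S)-3-hydroxy-2-methyl-2-(prop-2-en-1-yl)cyclopentylidene]-4-methylbenzenesulfonohydrazide
Conditions: TsNHNH2, EtOH, 60 °C
Reagents that add atoms: 4-methylbenzenesulfonohydrazide, Cc1ccc(cc1)S(=O)(=O)NN
Why: Hydrazone formation on the remaining cyclopentanone prepares its removal and touches no stereocentre (the C2 descriptor changes only through CIP priorities).

Step 4
Reactants: 5 N'-[(1E,2R,3S)-3-hydroxy-2-methyl-2-(prop-2-en-1-yl)cyclopentylidene]-4-methylbenzenesulfonohydrazide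
Product: 7 (1S,2S)-2-methyl-2-(prop-2-en-1-yl)cyclopentan-1-ol, via N-boryl tosylhydrazine 6 (not isolated)
Conditions: catecholborane (3 equiv), CHCl3, 0 °C to rt; then NaOAc·3H2O, reflux
Reagents that add atoms: none
Why: In this Kabalka variant of the Caglioti tosylhydrazone reduction, hydroboration of C=N followed by acetate-triggered loss of sulfinate and N2 leaves a CH2 group under mild conditions that spare the terminal alkene and both stereocentres.

Step 5
Reactants: 7 (1S,2S)-2-methyl-2-(prop-2-en-1-yl)cyclopentan-1-ol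
Product: 8 (2S)-2-methyl-2-(prop-2-en-1-yl)cyclopentan-1-one
Conditions: Dess–Martin periodinane, CH2Cl2, rt
Reagents that add atoms: none
Why: Dess–Martin oxidation of the secondary alcohol places the carbonyl on the carbon that will become the second quaternary centre, and the adjacent S quaternary carbon cannot epimerise.

Step 6
Reactants: 8 (2S)-2-methyl-2-(prop-2-en-1-yl)cyclopentan-1-one
Product: 9 (2S)-2-methyl-2-(2-oxopropyl)cyclopentan-1-one
Conditions: PdCl2 (10 mol%), CuCl (1 equiv), O2 (1 atm), DMF/H2O 7:1, rt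
Reagents that add atoms: water, O
Why: Tsuji–Wacker oxidation converts the terminal alkene with Markovnikov selectivity into the methyl ketone, giving the 1,4-diketone without touching the quaternary centre.

Step 7
Reactants: 9 (2S)-2-methyl-2-(2-oxopropyl)cyclopentan-1-one
Product: 10 (6aS)-6a-methyl-4,5,6,6a-tetrahydropentalen-2(1H)-one
Conditions: KOH, xylenes, 110 °C (Dean–Stark)
Reagents that add atoms: none
Why: Intramolecular aldol condensation of the methyl ketone onto the ring ketone is the only enolate pathway that can dehydrate, so it closes the cyclopentenone ring B while the non-enolisable quaternary centre is kept.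

Step 8
Reactants: 10 (6aS)-6a-methyl-4,5,6,6a-tetrahydropentalen-2(1H)-one
Product: 11 trimethyl{[(3aR,6aS)-3a,6a-dimethyl-1,3a,4,5,6,6a-hexahydropentalen-2-yl]oxy}silane
Conditions: Me2CuLi (from CuI and 2 MeLi), TMSCl, THF/Et2O, −78 to −30 °C; Et3N, pentane work-up, used crude
Reagents that add atoms: methyllithium, C[Li]; chlorotrimethylsilane, C[Si](C)(C)Cl
Why: In this TMSCl-accelerated Gilman conjugate addition the methyl can reach the ring-fusion carbon only from the face that gives a cis-fused bicyclo[3.3.0]octane, so the two methyls become cis, and silylation traps the enolate regiospecifically on the side of the new quaternary carbon.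

Step 9
Reactants: 11 trimethyl{[(3aR,6aS)-3a,6a-dimethyl-1,3a,4,5,6,6a-hexahydropentalen-2-yl]oxy}silane
Product: 14 (4aS,7aS)-4a,7a-dimethylhexahydrocyclopenta[c]pyran-3(1H)-one, via aldehyde acid 12 (not isolated), via hydroxy acid 13 (not isolated)
Conditions: O3, CH2Cl2/MeOH 3:1, −78 °C; NaBH4, −78 °C to rt; then 2 M HCl, rt
Reagents that add atoms: ozone, [O-][O+]=O
Why: Ozonolysis of the silyl enol ether cuts ring B exactly at the enol double bond into an aldehyde on the new quaternary carbon and a carboxylic acid on the CH2 arm, and borohydride reduction with acid lactonisation stores this differentiation in a δ-lactone without touching either quaternary centre.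

Step 10
Reactants: 14 (4aS,7aS)-4a,7a-dimethylhexahydrocyclopenta[c]pyran-3(1H)-one
Product: 15 (4aS,7aS)-4a,7a-dimethyloctahydrocyclopenta[c]pyran-3-ol (both anomers)
Conditions: i-Bu2AlH (1.1 equiv), CH2Cl2, −78 °C
Reagents that add atoms: none
Why: Partial hydride reduction of the lactone stops at the lactol because the tetrahedral aluminium hemiacetal is stable at low temperature.

Step 11
Reactants: 15 (4aS,7aS)-4a,7a-dimethyloctahydrocyclopenta[c]pyran-3-ol
Product: 16 [(1S,2S)-2-(1,3-dithian-2-ylmethyl)-1,2-dimethylcyclopentyl]methanol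
Conditions: HS(CH2)3SH, BF3·OEt2, CH2Cl2, −20 to 0 °C
Reagents that add atoms: propane-1,3-dithiol, SCCCS
Why: Lewis acid thioacetalisation of the open hydroxy-aldehyde form of the lactol installs the 1,3-dithiane (the acyl anion precursor) on the CH2 arm and releases the neopentyl alcohol on the other quaternary carbon.

Step 12
Reactants: 16 [(1S,2S)-2-(1,3-dithian-2-ylmethyl)-1,2-dimethylcyclopentyl]methanol
Product: 17 {[(1S,2S)-2-(1,3-dithian-2-ylmethyl)-1,2-dimethylcyclopentyl]methoxy}triethylsilane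
Conditions: Et3SiCl, imidazole, CH2Cl2, rt
Reagents that add atoms: chlorotriethylsilane, CC[Si](CC)(CC)Cl
Why: Silyl ether protection masks the only O–H so that the later strong base lithiates the dithiane alone, and this triethylsilyl ether can be removed by mild acid beside aryl silyl ethers.

**Aryl fragment**

Step 13
Reactants: 18 2-methyl-6-(prop-2-en-1-yl)phenol
Product: 19 2-methyl-6-(prop-2-en-1-yl)cyclohexa-2,5-diene-1,4-dione
Conditions: Co(salen) (C16H14CoN2O2, 5 mol%), O2 (1 atm), DMF, rt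
Reagents that add atoms: dioxygen, O=O
Why: Cobalt–salen catalysed aerobic oxidation of a 2,6-disubstituted phenol oxygenates the free para position and gives the p-benzoquinone.

Step 14
Reactants: 19 2-methyl-6-(prop-2-en-1-yl)cyclohexa-2,5-diene-1,4-dione
Product: 20 2-methyl-6-(prop-2-en-1-yl)benzene-1,4-diol
Conditions: Na2S2O4, Et2O/H2O, rt
Reagents that add atoms: none
Why: Dithionite reduction of the quinone to the hydroquinone is fast and leaves the allyl group alone.

Step 15
Reactants: 20 2-methyl-6-(prop-2-en-1-yl)benzene-1,4-diol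
Product: 21 1,4-bis(tert-butyldimethylsilyloxy)-2-methyl-6-(prop-2-en-1-yl)benzene
Conditions: t-BuMe2SiCl (2.5 equiv), imidazole, DMF, 50 °C
Reagents that add atoms: tert-butylchlorodimethylsilane, CC(C)(C)[Si](C)(C)Cl
Why: Double silyl ether formation protects the oxidation-prone hydroquinone with groups that survive base, hydride, organolithium and mild acid and fall to fluoride at the end.

Step 16
Reactants: 21 1,4-bis(tert-butyldimethylsilyloxy)-2-methyl-6-(prop-2-en-1-yl)benzene
Product: 22 2-[2,5-bis(tert-butyldimethylsilyloxy)-3-methylphenyl]acetaldehyde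
Conditions: OsO4 (2 mol%), NaIO4 (4 equiv), 2,6-lutidine, dioxane/H2O 3:1, rt
Reagents that add atoms: sodium periodate, [Na+].[O-]I(=O)(=O)=O; osmium tetroxide (catalytic oxygen carrier), O=[Os](=O)(=O)=O
Why: Lemieux–Johnson dihydroxylation and periodate cleavage shortens the allyl group to the arylacetaldehyde while avoiding ozone on the electron-rich arene.

Step 17
Reactants: 22 2-[2,5-bis(tert-butyldimethylsilyloxy)-3-methylphenyl]acetaldehyde; 23 ethyl 2-[bis(2,2,2-trifluoroethoxy)phosphoryl]propanoate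
Product: 25 ethyl (2Z)-4-[2,5-bis(tert-butyldimethylsilyloxy)-3-methylphenyl]-2-methylbut-2-enoate, via potassium phosphonate carbanion 24 (not isolated)
Conditions: 23, KN(SiMe3)2, 18-crown-6, THF, −78 °C; then 22, −78 °C
Reagents that add atoms: none
Why: In the Still–Gennari olefination the electron-poor bis(trifluoroethyl) phosphonate eliminates quickly from the kinetic adduct, which gives the Z trisubstituted enoate with the ester cis to the CH2Ar group, and the low temperature and absence of excess base prevent migration of the alkene toward the arene.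

Step 18
Reactants: 25 ethyl (2Z)-4-[2,5-bis(tert-butyldimethylsilyloxy)-3-methylphenyl]-2-methylbut-2-enoate
Product: 26 (2Z)-4-[2,5-bis(tert-butyldimethylsilyloxy)-3-methylphenyl]-2-methylbut-2-en-1-ol
Conditions: i-Bu2AlH (2.5 equiv), CH2Cl2, −78 °C
Reagents that add atoms: none
Why: 1,2-Reduction of the enoate by the aluminium hydride gives the allylic alcohol with the Z geometry unchanged.

Step 19
Reactants: 26 (2Z)-4-[2,5-bis(tert-butyldimethylsilyloxy)-3-methylphenyl]-2-methylbut-2-en-1-ol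
Product: 27 1-[(2Z)-4-bromo-3-methylbut-2-en-1-yl]-2,5-bis(tert-butyldimethylsilyloxy)-3-methylbenzene
Conditions: CBr4, PPh3, CH2Cl2, −20 °C
Reagents that add atoms: tetrabromomethane, BrC(Br)(Br)Br
Why: The Appel reaction turns the primary allylic alcohol into the bromide under neutral conditions at low temperature, so no allylic transposition or Z/E isomerisation takes place.

**Alkenyl fragment**

Step 20
Reactants: 28 2-methylbut-3-yn-2-ol
Product: 29 triethyl[(2-methylbut-3-yn-2-yl)oxy]silane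
Conditions: Et3SiCl, imidazole, DMAP (cat.), DMF, rt
Reagents that add atoms: chlorotriethylsilane, CC[Si](CC)(CC)Cl
Why: Silyl ether protection of the tertiary propargylic alcohol removes the acidic O–H before the organometallic steps.

Step 21
Reactants: 29 triethyl[(2-methylbut-3-yn-2-yl)oxy]silane
Product: 31 triethyl{[(3E)-4-iodo-2-methylbut-3-en-2-yl]oxy}silane, via alkenylzirconocene chloride 30 (not isolated)
Conditions: Cp2Zr(H)Cl, THF, rt; then I2, 0 °C
Reagents that add atoms: iodine, II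
Why: Hydrozirconation adds H and Zr syn with zirconium on the terminal carbon, and iodinolysis with retention gives the E alkenyl iodide.

**Fragment union and end game**

Step 22
Reactants: 17 {[(1S,2S)-2-(1,3-dithian-2-ylmethyl)-1,2-dimethylcyclopentyl]methoxy}triethylsilane; 27 1-[(2Z)-4-bromo-3-methylbut-2-en-1-yl]-2,5-bis(tert-butyldimethylsilyloxy)-3-methylbenzene
Product: 33 triethyl{[(1S,2S)-2-({2-[(2Z)-4-[2,5-bis(tert-butyldimethylsilyloxy)-3-methylphenyl]-2-methylbut-2-en-1-yl]-1,3-dithian-2-yl}methyl)-1,2-dimethylcyclopentyl]methoxy}silane, via 2-lithio-1,3-dithiane 32 (not isolated)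
Conditions: t-BuLi (1.05 equiv), THF/HMPA 10:1, −78 °C; then 27, −78 °C
Reagents that add atoms: none
Why: Corey–Seebach umpolung lets the soft dithiane anion displace the primary allylic bromide by SN2 at −78 °C with retention of the Z geometry, which builds the masked β,γ-unsaturated ketone.

Step 23
Reactants: 33 triethyl{[(1S,2S)-2-({2-[(2Z)-4-[2,5-bis(tert-butyldimethylsilyloxy)-3-methylphenyl]-2-methylbut-2-en-1-yl]-1,3-dithian-2-yl}methyl)-1,2-dimethylcyclopentyl]methoxy}silane
Product: 34 [(1S,2S)-2-({2-[(2Z)-4-[2,5-bis(tert-butyldimethylsilyloxy)-3-methylphenyl]-2-methylbut-2-en-1-yl]-1,3-dithian-2-yl}methyl)-1,2-dimethylcyclopentyl]methanol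
Conditions: PPTS, MeOH/CH2Cl2 1:1, 0 °C to rt
Reagents that add atoms: none
Why: Mild acid methanolysis removes the primary alkyl triethylsilyl ether selectively because aryl tert-butyldimethylsilyl ethers and the dithiane are stable to weak acid.

Step 24
Reactants: 34 [(1S,2S)-2-({2-[(2Z)-4-[2,5-bis(tert-butyldimethylsilyloxy)-3-methylphenyl]-2-methylbut-2-en-1-yl]-1,3-dithian-2-yl}methyl)-1,2-dimethylcyclopentyl]methanol
Product: 35 (1S,2S)-2-({2-[(2Z)-4-[2,5-bis(tert-butyldimethylsilyloxy)-3-methylphenyl]-2-methylbut-2-en-1-yl]-1,3-dithian-2-yl}methyl)-1,2-dimethylcyclopentane-1-carbaldehyde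
Conditions: SO3·pyridine, DMSO, i-Pr2NEt, CH2Cl2, 0 °C
Reagents that add atoms: none
Why: Parikh–Doering oxidation converts the neopentyl alcohol into the non-enolisable aldehyde and is compatible with the dithiane sulfur atoms.

Step 25
Reactants: 35 (1S,2S)-2-({2-[(2Z)-4-[2,5-bis(tert-butyldimethylsilyloxy)-3-methylphenyl]-2-methylbut-2-en-1-yl]-1,3-dithian-2-yl}methyl)-1,2-dimethylcyclopentane-1-carbaldehyde; 31 triethyl{[(3E)-4-iodo-2-methylbut-3-en-2-yl]oxy}silane
Product: 37 (1RS,2E)-1-[(1S,2S)-2-({2-[(2Z)-4-[2,5-bis(tert-butyldimethylsilyloxy)-3-methylphenyl]-2-methylbut-2-en-1-yl]-1,3-dithian-2-yl}methyl)-1,2-dimethylcyclopentyl]-4-methyl-4-(triethylsilyloxy)pent-2-en-1-ol, via alkenyllithium 36 (not isolated)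
Conditions: 31 (2 equiv), t-BuLi (4 equiv), Et2O, −78 °C; then 35, −78 °C
Reagents that add atoms: none
Why: Lithium–iodine exchange keeps the E geometry and the alkenyllithium undergoes 1,2-addition to the aldehyde, which cannot enolise, while the ketone stays masked as the dithiane, and the new carbinol centre forms as an epimer mixture that the next step erases.

Step 26
Reactants: 37 (1RS,2E)-1-[(1S,2S)-2-({2-[(2Z)-4-[2,5-bis(tert-butyldimethylsilyloxy)-3-methylphenyl]-2-methylbut-2-en-1-yl]-1,3-dithian-2-yl}methyl)-1,2-dimethylcyclopentyl]-4-methyl-4-(triethylsilyloxy)pent-2-en-1-ol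
Product: 38 (2E)-1-[(1S,2S)-2-({2-[(2Z)-4-[2,5-bis(tert-butyldimethylsilyloxy)-3-methylphenyl]-2-methylbut-2-en-1-yl]-1,3-dithian-2-yl}methyl)-1,2-dimethylcyclopentyl]-4-methyl-4-(triethylsilyloxy)pent-2-en-1-one
Conditions: MnO2 (activated, 20 equiv), CH2Cl2, rt
Reagents that add atoms: none
Why: Allylic oxidation with MnO2 is selective for the allylic carbinol, leaves the dithiane, the silyl ethers and both alkenes alone and removes the undefined stereocentre.

Step 27
Reactants: 38 (2E)-1-[(1S,2S)-2-({2-[(2Z)-4-[2,5-bis(tert-butyldimethylsilyloxy)-3-methylphenyl]-2-methylbut-2-en-1-yl]-1,3-dithian-2-yl}methyl)-1,2-dimethylcyclopentyl]-4-methyl-4-(triethylsilyloxy)pent-2-en-1-one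
Product: 39 (2E)-1-[(1S,2S)-2-{(4Z)-6-[2,5-bis(tert-butyldimethylsilyloxy)-3-methylphenyl]-4-methyl-2-oxohex-4-en-1-yl}-1,2-dimethylcyclopentyl]-4-methyl-4-(triethylsilyloxy)pent-2-en-1-one
Conditions: MeI (excess), CaCO3, MeCN/H2O 9:1, 45 °C
Reagents that add atoms: water, O
Why: Alkylative dethioacetalisation (S-methylation, then buffered hydrolysis) unmasks the ketone under near-neutral conditions that avoid conjugation of the β,γ-alkene and Z/E scrambling.

Step 28
Reactants: 39 (2E)-1-[(1S,2S)-2-{(4Z)-6-[2,5-bis(tert-butyldimethylsilyloxy)-3-methylphenyl]-4-methyl-2-oxohex-4-en-1-yl}-1,2-dimethylcyclopentyl]-4-methyl-4-(triethylsilyloxy)pent-2-en-1-one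
Product: 40 (2E)-1-[(1S,2S)-2-[(4Z)-6-(2,5-dihydroxy-3-methylphenyl)-4-methyl-2-oxohex-4-en-1-yl]-1,2-dimethylcyclopentyl]-4-hydroxy-4-methylpent-2-en-1-one (CNP0212540.3)
Conditions: Bu4NF, AcOH (1:1), THF, 0 °C to rt, argon
Reagents that add atoms: none
Why: Acetic acid-buffered fluoride desilylation cleaves the two aryl silyl ethers and the tertiary triethylsilyl ether in one operation without exposing the enone, the β,γ-unsaturated ketone or the air-sensitive hydroquinone to base.

## Compound list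

1 | 2-methylcyclopentane-1,3-dione | CC1C(=O)CCC1=O | starting material
2 | 3-bromoprop-1-ene (allyl bromide) | C=CCBr | starting material
3 | 2-methyl-2-(prop-2-en-1-yl)cyclopentane-1,3-dione | C=CCC1(C)C(=O)CCC1=O | intermediate
4 | (2S,3S)-3-hydroxy-2-methyl-2-(prop-2-en-1-yl)cyclopentan-1-one | C=CC[C@]1(C)C(=O)CC[C@@H]1O | intermediate
5 | N'-[(1E,2R,3S)-3-hydroxy-2-methyl-2-(prop-2-en-1-yl)cyclopentylidene]-4-methylbenzenesulfonohydrazide | C=CC[C@]1(C)/C(=N/NS(=O)(=O)c2ccc(C)cc2)CC[C@@H]1O | intermediate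
6 | N'-(1,3,2-benzodioxaborol-2-yl)-N'-[(1RS,2R,3S)-3-(1,3,2-benzodioxaborol-2-yloxy)-2-methyl-2-(prop-2-en-1-yl)cyclopentyl]-4-methylbenzenesulfonohydrazide (C1 epimers) | C=CC[C@]1(C)C(N(NS(=O)(=O)c2ccc(C)cc2)B2Oc3ccccc3O2)CC[C@@H]1OB1Oc2ccccc2O1 | intermediate (not isolated)
7 | (1S,2S)-2-methyl-2-(prop-2-en-1-yl)cyclopentan-1-ol | C=CC[C@]1(C)CCC[C@@H]1O | intermediate
8 | (2S)-2-methyl-2-(prop-2-en-1-yl)cyclopentan-1-one | C=CC[C@]1(C)CCCC1=O | intermediate
9 | (2S)-2-methyl-2-(2-oxopropyl)cyclopentan-1-one | CC(=O)C[C@]1(C)CCCC1=O | intermediate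
10 | (6aS)-6a-methyl-4,5,6,6a-tetrahydropentalen-2(1H)-one | O=C1C[C@]2(C)CCCC2=C1 | intermediate
11 | trimethyl{[(3aR,6aS)-3a,6a-dimethyl-1,3a,4,5,6,6a-hexahydropentalen-2-yl]oxy}silane (cis-fused, methyls cis) | C[Si](C)(C)OC1=C[C@@]2(C)CCC[C@@]2(C)C1 | intermediate
12 | 2-[(1S,2S)-2-formyl-1,2-dimethylcyclopentyl]acetic acid | O=C[C@@]1(C)CCC[C@@]1(C)CC(=O)O | intermediate (not isolated)
13 | 2-[(1S,2S)-2-(hydroxymethyl)-1,2-dimethylcyclopentyl]acetic acid | OC[C@@]1(C)CCC[C@@]1(C)CC(=O)O | intermediate (not isolated)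
14 | (4aS,7aS)-4a,7a-dimethylhexahydrocyclopenta[c]pyran-3(1H)-one (cis-fused δ-lactone) | O=C1C[C@]2(C)CCC[C@]2(C)CO1 | intermediate
15 | (4aS,7aS)-4a,7a-dimethyloctahydrocyclopenta[c]pyran-3-ol (both anomers) | OC1C[C@]2(C)CCC[C@]2(C)CO1 | intermediate
16 | [(1S,2S)-2-(1,3-dithian-2-ylmethyl)-1,2-dimethylcyclopentyl]methanol | OC[C@@]1(C)CCC[C@@]1(C)CC1SCCCS1 | intermediate
17 | {[(1S,2S)-2-(1,3-dithian-2-ylmethyl)-1,2-dimethylcyclopentyl]methoxy}triethylsilane | CC[Si](CC)(CC)OC[C@@]1(C)CCC[C@@]1(C)CC1SCCCS1 | intermediate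
18 | 2-methyl-6-(prop-2-en-1-yl)phenol | C=CCc1cccc(C)c1O | starting material
19 | 2-methyl-6-(prop-2-en-1-yl)cyclohexa-2,5-diene-1,4-dione | C=CCC1=CC(=O)C=C(C)C1=O | intermediate
20 | 2-methyl-6-(prop-2-en-1-yl)benzene-1,4-diol | C=CCc1cc(O)cc(C)c1O | intermediate
21 | 1,4-bis(tert-butyldimethylsilyloxy)-2-methyl-6-(prop-2-en-1-yl)benzene | C=CCc1cc(O[Si](C)(C)C(C)(C)C)cc(C)c1O[Si](C)(C)C(C)(C)C | intermediate
22 | 2-[2,5-bis(tert-butyldimethylsilyloxy)-3-methylphenyl]acetaldehyde | O=CCc1cc(O[Si](C)(C)C(C)(C)C)cc(C)c1O[Si](C)(C)C(C)(C)C | intermediate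
23 | ethyl 2-[bis(2,2,2-trifluoroethoxy)phosphoryl]propanoate | CCOC(=O)C(C)P(=O)(OCC(F)(F)F)OCC(F)(F)F | starting material
24 | potassium 2-[bis(2,2,2-trifluoroethoxy)phosphoryl]-1-ethoxy-1-oxopropan-2-ide | [K+].CCOC(=O)[C-](C)P(=O)(OCC(F)(F)F)OCC(F)(F)F | intermediate (not isolated)
25 | ethyl (2Z)-4-[2,5-bis(tert-butyldimethylsilyloxy)-3-methylphenyl]-2-methylbut-2-enoate | CCOC(=O)/C(C)=C\Cc1cc(O[Si](C)(C)C(C)(C)C)cc(C)c1O[Si](C)(C)C(C)(C)C | intermediate
26 | (2Z)-4-[2,5-bis(tert-butyldimethylsilyloxy)-3-methylphenyl]-2-methylbut-2-en-1-ol | OC/C(C)=C\Cc1cc(O[Si](C)(C)C(C)(C)C)cc(C)c1O[Si](C)(C)C(C)(C)C | intermediate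
27 | 1-[(2Z)-4-bromo-3-methylbut-2-en-1-yl]-2,5-bis(tert-butyldimethylsilyloxy)-3-methylbenzene | BrC/C(C)=C\Cc1cc(O[Si](C)(C)C(C)(C)C)cc(C)c1O[Si](C)(C)C(C)(C)C | intermediate
28 | 2-methylbut-3-yn-2-ol | C#CC(C)(C)O | starting material
29 | triethyl[(2-methylbut-3-yn-2-yl)oxy]silane | C#CC(C)(C)O[Si](CC)(CC)CC | intermediate
30 | chlorobis(cyclopentadienyl)[(1E)-3-methyl-3-(triethylsilyloxy)but-1-en-1-yl]zirconium (Cp rings drawn σ-bonded) | CC[Si](CC)(CC)OC(C)(C)/C=C/[Zr](Cl)(C1C=CC=C1)C1C=CC=C1 | intermediate (not isolated)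
31 | triethyl{[(3E)-4-iodo-2-methylbut-3-en-2-yl]oxy}silane | CC[Si](CC)(CC)OC(C)(C)/C=C/I | intermediate
32 | {2-[((1S,2S)-1,2-dimethyl-2-{[(triethylsilyl)oxy]methyl}cyclopentyl)methyl]-1,3-dithian-2-yl}lithium | CC[Si](CC)(CC)OC[C@@]1(C)CCC[C@@]1(C)CC1([Li])SCCCS1 | intermediate (not isolated)
33 | triethyl{[(1S,2S)-2-({2-[(2Z)-4-[2,5-bis(tert-butyldimethylsilyloxy)-3-methylphenyl]-2-methylbut-2-en-1-yl]-1,3-dithian-2-yl}methyl)-1,2-dimethylcyclopentyl]methoxy}silane | CC[Si](CC)(CC)OC[C@@]1(C)CCC[C@@]1(C)CC1(C/C(C)=C\Cc2cc(O[Si](C)(C)C(C)(C)C)cc(C)c2O[Si](C)(C)C(C)(C)C)SCCCS1 | intermediate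
34 | [(1S,2S)-2-({2-[(2Z)-4-[2,5-bis(tert-butyldimethylsilyloxy)-3-methylphenyl]-2-methylbut-2-en-1-yl]-1,3-dithian-2-yl}methyl)-1,2-dimethylcyclopentyl]methanol | OC[C@@]1(C)CCC[C@@]1(C)CC1(C/C(C)=C\Cc2cc(O[Si](C)(C)C(C)(C)C)cc(C)c2O[Si](C)(C)C(C)(C)C)SCCCS1 | intermediate
35 | (1S,2S)-2-({2-[(2Z)-4-[2,5-bis(tert-butyldimethylsilyloxy)-3-methylphenyl]-2-methylbut-2-en-1-yl]-1,3-dithian-2-yl}methyl)-1,2-dimethylcyclopentane-1-carbaldehyde | O=C[C@@]1(C)CCC[C@@]1(C)CC1(C/C(C)=C\Cc2cc(O[Si](C)(C)C(C)(C)C)cc(C)c2O[Si](C)(C)C(C)(C)C)SCCCS1 | intermediate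
36 | [(1E)-3-methyl-3-(triethylsilyloxy)but-1-en-1-yl]lithium | CC[Si](CC)(CC)OC(C)(C)/C=C/[Li] | intermediate (not isolated)
37 | (1RS,2E)-1-[(1S,2S)-2-({2-[(2Z)-4-[2,5-bis(tert-butyldimethylsilyloxy)-3-methylphenyl]-2-methylbut-2-en-1-yl]-1,3-dithian-2-yl}methyl)-1,2-dimethylcyclopentyl]-4-methyl-4-(triethylsilyloxy)pent-2-en-1-ol (carbinol epimers) | CC[Si](CC)(CC)OC(C)(C)/C=C/C(O)[C@@]1(C)CCC[C@@]1(C)CC1(C/C(C)=C\Cc2cc(O[Si](C)(C)C(C)(C)C)cc(C)c2O[Si](C)(C)C(C)(C)C)SCCCS1 | intermediate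
38 | (2E)-1-[(1S,2S)-2-({2-[(2Z)-4-[2,5-bis(tert-butyldimethylsilyloxy)-3-methylphenyl]-2-methylbut-2-en-1-yl]-1,3-dithian-2-yl}methyl)-1,2-dimethylcyclopentyl]-4-methyl-4-(triethylsilyloxy)pent-2-en-1-one | CC[Si](CC)(CC)OC(C)(C)/C=C/C(=O)[C@@]1(C)CCC[C@@]1(C)CC1(C/C(C)=C\Cc2cc(O[Si](C)(C)C(C)(C)C)cc(C)c2O[Si](C)(C)C(C)(C)C)SCCCS1 | intermediate
39 | (2E)-1-[(1S,2S)-2-{(4Z)-6-[2,5-bis(tert-butyldimethylsilyloxy)-3-methylphenyl]-4-methyl-2-oxohex-4-en-1-yl}-1,2-dimethylcyclopentyl]-4-methyl-4-(triethylsilyloxy)pent-2-en-1-one | CC[Si](CC)(CC)OC(C)(C)/C=C/C(=O)[C@@]1(C)CCC[C@@]1(C)CC(=O)C/C(C)=C\Cc1cc(O[Si](C)(C)C(C)(C)C)cc(C)c1O[Si](C)(C)C(C)(C)C | intermediate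
40 | (2E)-1-[(1S,2S)-2-[(4Z)-6-(2,5-dihydroxy-3-methylphenyl)-4-methyl-2-oxohex-4-en-1-yl]-1,2-dimethylcyclopentyl]-4-hydroxy-4-methylpent-2-en-1-one | C/C(=C/Cc1cc(O)cc(C)c1O)CC(=O)C[C@]1(C)CCC[C@]1(C)C(=O)/C=C/C(C)(C)O | target

## Step count and risks

Total step count: 28. Longest linear sequence: 19 steps (steps 1 to 12 and 22 to 28, from 1 to 40); the aryl fragment takes 7 steps and the alkenyl fragment 2.

The three steps most likely to fail:

First, step 4. Reduction of a hindered α-quaternary tosylhydrazone can stall or give alkene by-products. The fallback sets out from 4 and removes the ketone by radical deoxygenation of the derived alcohol instead. Silylation (t-BuMe2SiCl, imidazole, DMF) gives (2S,3S)-3-(tert-butyldimethylsilyloxy)-2-methyl-2-(prop-2-en-1-yl)cyclopentan-1-one F1. NaBH4 (MeOH, 0 °C) gives (1RS,2R,3S)-3-(tert-butyldimethylsilyloxy)-2-methyl-2-(prop-2-en-1-yl)cyclopentan-1-ol F2. NaH, CS2 and MeI (THF) give the xanthate O-[(1RS,2R,3S)-3-(tert-butyldimethylsilyloxy)-2-methyl-2-(prop-2-en-1-yl)cyclopentyl] S-methyl carbonodithioate F3. Barton–McCombie reduction (Bu3SnH, AIBN, toluene, 110 °C) gives tert-butyldimethyl{[(1S,2S)-2-methyl-2-(prop-2-en-1-yl)cyclopentyl]oxy}silane F4, and Bu4NF (THF) returns alcohol 7, where the route is rejoined.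

Second, step 8. Conjugate addition that creates a quaternary carbon next to an existing one can be slow, and 1,2-addition or enolate loss on work-up would cost material. The fallback sets out from 10 and brings the methyl in as a CH2 group. Corey–Chaykovsky cyclopropanation (Me3S(O)I, NaH, DMSO, 50 °C) gives the cyclopropyl ketone (1S,3R,6S)-6-methyltricyclo[4.3.0.0(1,3)]nonan-4-one F5, the CH2 entering cis to the angular methyl because only that face gives a cis ring fusion. Lithium in liquid NH3/THF (−78 °C) then cleaves the exocyclic cyclopropane bond that overlaps with the carbonyl π system. This delivers the angular methyl and the same regiodefined lithium enolate, which after removal of ammonia is silylated (TMSCl, Et3N) to rejoin the route at 11.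

Third, step 22. The strongly basic dithiane anion may cause 1,4-elimination of HBr from 27 toward an aryl-conjugated diene instead of substitution. The fallback reverses the polarity and sets out from bromide 27 and lactone 14. PhSO2Na (DMF, rt) turns 27 into the allylic sulfone 1-[(2Z)-4-(benzenesulfonyl)-3-methylbut-2-en-1-yl]-2,5-bis(tert-butyldimethylsilyloxy)-3-methylbenzene F6. Its α-lithio derivative (n-BuLi, THF, −78 °C, 2 equiv) is acylated by lactone 14 to give the hydroxy β-keto sulfone (4Z)-3-(benzenesulfonyl)-6-[2,5-bis(tert-butyldimethylsilyloxy)-3-methylphenyl]-1-[(1S,2S)-2-(hydroxymethyl)-1,2-dimethylcyclopentyl]-4-methylhex-4-en-2-one F7. Reductive desulfonylation with SmI2 (THF/MeOH, −78 °C) gives the hydroxy ketone (4Z)-6-[2,5-bis(tert-butyldimethylsilyloxy)-3-methylphenyl]-1-[(1S,2S)-2-(hydroxymethyl)-1,2-dimethylcyclopentyl]-4-methylhex-4-en-2-one F8. Thioketalisation (propane-1,3-dithiol, BF3·OEt2, CH2Cl2, −20 °C) then gives 34, where the route is rejoined, so steps 10 to 12, 22 and 23 are bypassed.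

Further compounds
F1 | step 4 | (2S,3S)-3-(tert-butyldimethylsilyloxy)-2-methyl-2-(prop-2-en-1-yl)cyclopentan-1-one | C=CC[C@]1(C)C(=O)CC[C@@H]1O[Si](C)(C)C(C)(C)C
F2 | step 4 | (1RS,2R,3S)-3-(tert-butyldimethylsilyloxy)-2-methyl-2-(prop-2-en-1-yl)cyclopentan-1-ol | C=CC[C@]1(C)C(O)CC[C@@H]1O[Si](C)(C)C(C)(C)C
F3 | step 4 | O-[(1RS,2R,3S)-3-(tert-butyldimethylsilyloxy)-2-methyl-2-(prop-2-en-1-yl)cyclopentyl] S-methyl carbonodithioate | C=CC[C@]1(C)C(OC(=S)SC)CC[C@@H]1O[Si](C)(C)C(C)(C)C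
F4 | step 4 | tert-butyldimethyl{[(1S,2S)-2-methyl-2-(prop-2-en-1-yl)cyclopentyl]oxy}silane | C=CC[C@]1(C)CCC[C@@H]1O[Si](C)(C)C(C)(C)C
F5 | step 8 | (1S,3R,6S)-6-methyltricyclo[4.3.0.0(1,3)]nonan-4-one | O=C1C[C@]2(C)CCC[C@@]23C[C@@H]13
F6 | step 22 | 1-[(2Z)-4-(benzenesulfonyl)-3-methylbut-2-en-1-yl]-2,5-bis(tert-butyldimethylsilyloxy)-3-methylbenzene | O=S(=O)(C/C(C)=C\Cc1cc(O[Si](C)(C)C(C)(C)C)cc(C)c1O[Si](C)(C)C(C)(C)C)c1ccccc1
F7 | step 22 | (4Z)-3-(benzenesulfonyl)-6-[2,5-bis(tert-butyldimethylsilyloxy)-3-methylphenyl]-1-[(1S,2S)-2-(hydroxymethyl)-1,2-dimethylcyclopentyl]-4-methylhex-4-en-2-one (C3 epimers) | OC[C@@]1(C)CCC[C@@]1(C)CC(=O)C(S(=O)(=O)c1ccccc1)/C(C)=C\Cc1cc(O[Si](C)(C)C(C)(C)C)cc(C)c1O[Si](C)(C)C(C)(C)C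
F8 | step 22 | (4Z)-6-[2,5-bis(tert-butyldimethylsilyloxy)-3-methylphenyl]-1-[(1S,2S)-2-(hydroxymethyl)-1,2-dimethylcyclopentyl]-4-methylhex-4-en-2-one | OC[C@@]1(C)CCC[C@@]1(C)CC(=O)C/C(C)=C\Cc1cc(O[Si](C)(C)C(C)(C)C)cc(C)c1O[Si](C)(C)C(C)(C)C
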